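## Retrosynthetic overview

1. Numbering and rings: ring A pyrrolidine (N4, C1–C3, C9a); ring B azepine (N4, C5–C9, C9a); ring C butenolide fused at C5–C6; ring D spiro γ-lactone on C9 (O–C9–C10–C11–C12); ring E γ-lactone on C3 (C18–C21, methyl on C20).
2. Last disconnections: the N4–C5 N,O-acetal (rings B and C) goes back to a secondary amine and a γ-hydroxybutenolide (from a 2-silylfuran by photooxygenation). Ring D goes back to a δ-lactam by N4→O acyl shift.
3. Key disconnection C9–C10: the δ-lactam ring N4–C12–C11–C10–C9–C9a is closed by SmI2-mediated reductive addition of a C10 iodide to the C9 ketone, with C11 brought in preset.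
4. Enabling feature: the ring-D oxygen on C9 is vicinal to N4 (N4–C9a–C9–O). The lactone acyl carbon C12 can therefore be parked on N4 as a tether for a six-membered closure, then moved to oxygen through the five-membered N4–C9a–C9–O–C12 array, which also frees N4 for ring B.
5. Precursor assembly and ring order: Boc-L-pyroglutamate (ring A, C9a); vinylogous Mannich reaction and hydrogenation (ring E, C3, C18, C20); Fukuyama ketone synthesis with a silylfuryl-ethylzinc (C5–C8); N-acylation with (S)-3-bromo-2-methylpropanoyl chloride (C10–C12). Rings form in the order A, E, temporary lactam, C, then D and B together.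

Key step: step 16

Assumption: C5 of the N,O-acetal can equilibrate through the ring-opened iminium carboxylate, and the (5S) configuration of the target is taken to be the more stable one. Compounds 1, 4, 9 and 14 are taken as commercial.

## Route

Step 1
Reactants: 1 benzyl (2S)-1-Boc-5-oxopyrrolidine-2-carboxylate
Product: 3 benzyl (2S)-1-Boc-5-methoxypyrrolidine-2-carboxylate (C5 epimers), via hemiaminal 2 (not isolated)
Conditions: LiBHEt3, THF, −78 °C; then MeOH, PPTS (cat.), rt
Reagents that add atoms: methanol (CO)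
Why: Chemoselective hydride reduction of the imide-like N-Boc lactam carbonyl (the benzyl ester is left alone at −78 °C) gives the hemiaminal, which acid-catalysed acetal exchange converts into the stable N-acyliminium precursor without touching C9a.

Step 2
Reactants: 4 3-methylfuran-2(5H)-one
Product: 5 [(3-methylfuran-2-yl)oxy]tri(propan-2-yl)silane
Conditions: TIPSOTf, Et3N, CH2Cl2, 0 °C
Reagents that add atoms: triisopropylsilyl trifluoromethanesulfonate (CC(C)[Si](OS(=O)(=O)C(F)(F)F)(C(C)C)C(C)C)
Why: Soft enolisation of the butenolide with a silyl triflate and an amine gives the aromatic 2-silyloxyfuran, the standard dienolate equivalent for vinylogous Mannich reactions.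

Step 3
Reactants: 3 methoxy N,O-acetal; 5 silyloxyfuran
Product: 6 benzyl (2S,5S)-1-Boc-5-[(2S)-4-methyl-5-oxo-2,5-dihydrofuran-2-yl]pyrrolidine-2-carboxylate
Conditions: TIPSOTf (10 mol%), CH2Cl2, −78 °C
Reagents that add atoms: none
Why: Vinylogous Mannich reaction in which the silyl triflate ionises 3 to the N-acyliminium ion and 5 attacks through its C5 anti to the ester (2,5-trans ring A) with the usual threo preference of silyloxyfuran additions to cyclic N-acyliminium ions, which should set C3 and C18 as (S,S); minor diastereomers would be removed by chromatography.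

Step 4
Reactants: 6 butenolide benzyl ester
Product: 7 (2S,5S)-1-Boc-5-[(2S,4S)-4-methyl-5-oxooxolan-2-yl]pyrrolidine-2-carboxylic acid
Conditions: H2 (1 atm), Pd/C (10%), EtOAc, rt
Reagents that add atoms: none
Why: Heterogeneous hydrogenation should deliver hydrogen to the butenolide face anti to the pyrrolidine substituent on C18, giving the cis-disubstituted lactone (C20 S), and the same operation hydrogenolyses the benzyl ester.

Step 5
Reactants: 7 N-Boc acid
Product: 8 S-ethyl (2S,5S)-1-Boc-5-[(2S,4S)-4-methyl-5-oxooxolan-2-yl]pyrrolidine-2-carbothioate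
Conditions: EtSH, EDC·HCl, DMAP (cat.), CH2Cl2, 0 °C → rt
Reagents that add atoms: ethanethiol (CCS)
Why: Carbodiimide (Steglich-type) thioesterification of a urethane-protected amino acid, which does not epimerise C9a, provides the acyl donor for the Fukuyama coupling.

Step 6
Reactants: 9 (2S)-3-bromo-2-methylpropan-1-ol
Product: 10 (2S)-3-bromo-2-methylpropanoic acid
Conditions: TEMPO (cat.), PhI(OAc)2, MeCN/H2O, rt
Reagents that add atoms: water (O)
Why: Oxoammonium (TEMPO) oxidation of the primary alcohol to the acid via the aldehyde hydrate under near-neutral conditions leaves the C–Br bond and the α-stereocentre (the future C11) intact.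

Step 7
Reactants: 10 bromo acid
Product: 11 (2S)-3-bromo-2-methylpropanoyl chloride
Conditions: (COCl)2, DMF (cat.), CH2Cl2, 0 °C → rt
Reagents that add atoms: oxalyl chloride (O=C(Cl)C(=O)Cl)
Why: Standard acid chloride formation through the catalytic Vilsmeier species, run without base so that no ketene forms and the future C11 keeps its configuration.

Step 8
Reactants: 8 N-Boc thioester; 11 acid chloride
Product: 13 S-ethyl (2S,5S)-1-[(2S)-3-bromo-2-methylpropanoyl]-5-[(2S,4S)-4-methyl-5-oxooxolan-2-yl]pyrrolidine-2-carbothioate, via pyrrolidinium trifluoroacetate 12 (not isolated)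
Conditions: TFA, CH2Cl2, 0 °C; evaporate; then 11, NaHCO3 (sat. aq)/CH2Cl2, 0 °C → rt
Reagents that add atoms: none
Why: Acidolysis of the Boc group followed by Schotten–Baumann N-acylation in a bicarbonate-buffered two-phase system (as used for acylating proline with 3-halo-2-methylpropanoyl chlorides) avoids tertiary-amine bases that would cause ketene formation or HBr elimination.

Step 9
Reactants: 14 (furan-3-yl)methanol
Product: 17 [2-(trimethylsilyl)furan-3-yl]methanol, via dilithio species 15 (not isolated), via bis-silyl compound 16 (not isolated)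
Conditions: n-BuLi (2.2 equiv), THF, −78 → 0 °C; Me3SiCl (2.3 equiv), −78 °C → rt; then K2CO3 (cat.), MeOH, 0 °C
Reagents that add atoms: chlorotrimethylsilane (C[Si](C)(C)Cl)
Why: Alkoxide-directed ortho-lithiation at C2 of the furan, C- and O-silylation, and mild methanolysis of the labile O–Si bond install the silyl group that later dictates the regiochemistry of the photooxygenation.

Step 10
Reactants: 17 2-silyl furylmethanol
Product: 19 [4-iodo-2-(trimethylsilyl)furan-3-yl]methanol, via 4-lithio dianion 18 (not isolated)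
Conditions: n-BuLi (2.2 equiv), DME, 0 °C; then I2, −78 °C
Reagents that add atoms: iodine (II)
Why: With C2 blocked by silicon the lithium alkoxide directs a second lithiation to C4 (directed ortho-metalation in DME), and iodine quench gives the 3,4-disubstituted furan regiospecifically.

Step 11
Reactants: 19 iodo furylmethanol
Product: 21 (4-iodo-3-methylfuran-2-yl)trimethylsilane, via mesylate 20 (not isolated)
Conditions: MsCl, Et3N, CH2Cl2, −20 °C; then LiBHEt3, THF, −20 → 0 °C
Reagents that add atoms: none
Why: Mesylation of the activated furylmethyl alcohol and SN2 hydride displacement turn the directing group into the C-methyl group of ring C, while the aryl iodide is inert to the borohydride at this temperature.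

Step 12
Reactants: 21 iodofuran
Product: 23 2-[4-methyl-5-(trimethylsilyl)furan-3-yl]ethan-1-ol, via furylmagnesium chloride 22 (not isolated)
Conditions: i-PrMgCl·LiCl, THF, 0 °C → rt; then CuI (10 mol%), ethylene oxide, −20 °C → rt
Reagents that add atoms: ethylene oxide (C1CO1)
Why: Iodine–magnesium exchange gives a 3-furyl Grignard reagent that does not migrate to the α-position, and its CuI-catalysed opening of ethylene oxide adds the C7–C8 unit.

Step 13
Reactants: 23 furylethanol
Product: 24 [4-(2-iodoethyl)-3-methylfuran-2-yl]trimethylsilane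
Conditions: I2, PPh3, imidazole, CH2Cl2, 0 °C
Reagents that add atoms: iodine (II)
Why: Appel-type iodination of the primary alcohol under imidazole-buffered conditions spares the acid-labile silylfuran.

Step 14
Reactants: 24 iodoethylfuran; 13 N-acyl thioester
Product: 26 (3S,5S)-5-[(2S,5S)-1-[(2S)-3-bromo-2-methylpropanoyl]-5-{3-[4-methyl-5-(trimethylsilyl)furan-3-yl]propanoyl}pyrrolidin-2-yl]-3-methyloxolan-2-one, via alkylzinc iodide 25 (not isolated)
Conditions: Zn dust (activated), THF, 40 °C; then 13, PdCl2(PPh3)2 (5 mol%), toluene/THF, rt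
Reagents that add atoms: none
Why: Fukuyama coupling of the alkylzinc iodide with the thioester gives the ketone without over-addition and without touching the lactone, the amide, the alkyl bromide or the C9a stereocentre.

Step 15
Reactants: 26 bromo ketone
Product: 27 the corresponding iodide, (3S,5S)-5-[(2S,5S)-1-[(2S)-3-iodo-2-methylpropanoyl]-5-{3-[4-methyl-5-(trimethylsilyl)furan-3-yl]propanoyl}pyrrolidin-2-yl]-3-methyloxolan-2-one
Conditions: NaI, acetone, 50 °C, dark
Reagents that add atoms: sodium iodide ([Na+].[I-])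
Why: Finkelstein exchange (SN2, driven by precipitation of NaBr) gives the more easily reduced primary iodide under neutral conditions that do not epimerise C9a or C11.

Step 16
Reactants: 27 iodo-amide ketone
Product: 29 (3S,6R,8S,8aS)-8-hydroxy-6-methyl-3-[(2S,4S)-4-methyl-5-oxooxolan-2-yl]-8-{2-[4-methyl-5-(trimethylsilyl)furan-3-yl]ethyl}indolizidin-5-one, via alkylsamarium diiodide 28 (not isolated)
Conditions: SmI2 (2.5 equiv), NiI2 (2 mol%), THF, −78 → 0 °C, slow addition of 27; aq NH4Cl
Reagents that add atoms: none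
Why: SmI2 (with catalytic NiI2 to speed up C–I activation) reduces the primary C10–I bond to alkylsamarium 28, which adds to the tethered C9 ketone; the closest known reaction type is the samarium Barbier cyclisation of ω-iodoalkyl ketones to six-membered carbinols, and the step joins two electrophilic carbons (C10 and the carbonyl carbon C9) by reductive polarity reversal. The ring closed is the six-membered δ-lactam N4–C12–C11–C10–C9–C9a, in a 6-exo-trig mode (the C=O is exocyclic to the forming ring). The new quaternary stereocentre C9 is controlled by the tether: C10 hangs from N4 and must reach C9 syn to the C9a–N4 bond, and in the half-chair fixed by the planar amide and the fused ring A (C1 pseudo-equatorial) the CH2CH2-furyl chain should take the equatorial site next to H-9a while the oxygen goes axial, anti to C9a–H, which is the required (9S) arrangement. The preset C11 methyl group reinforces this, because in the epimeric transition state it would be 1,3-diaxial to the chain, and C11 itself is never enolised. The selectivity needed is reduction of C–I in preference to the α-amido ketone (which could otherwise lose N4 reductively) and to the lactone; it is secured by the iodide being far easier to reduce than a dialkyl ketone in THF without HMPA, by the nickel catalysis at low temperature, and by the fast capture of the C10 radical, which limits 1,5-hydrogen transfer.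

Step 17
Reactants: 29 hydroxy lactam silylfuran
Product: 31 5-hydroxy-4-(2-{(3S,6R,8S,8aS)-8-hydroxy-6-methyl-3-[(2S,4S)-4-methyl-5-oxooxolan-2-yl]-5-oxoindolizidin-8-yl}ethyl)-3-methylfuran-2(5H)-one (hemiacetal epimers), via silyl ester 30 (not isolated)
Conditions: O2, hν (visible), tetraphenylporphyrin (cat.), CH2Cl2, −78 °C; then THF/H2O, rt
Reagents that add atoms: oxygen (O=O)
Why: Photooxygenation: [4+2] addition of singlet oxygen gives an endoperoxide that collapses by 1,2-silyl shift to silyl ester 30, so the lactone carbonyl appears at the silicon-bearing carbon next to C–CH3, and hydrolysis on work-up closes the γ-hydroxybutenolide with C5 as the hemiacetal carbon.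

Step 18
Reactants: 31 hydroxy lactam hydroxybutenolide
Product: 34 the target CNP0155196.1, via ammonium salt 32 (not isolated), via iminium salt 33 (not isolated)
Conditions: HCl (4 M in dioxane), CH2Cl2, 0 → 40 °C; evaporate; then NaOAc, AcOH, 4 Å MS, 40 °C; cold aq NaHCO3 work-up
Reagents that add atoms: none
Why: Acid-mediated N→O acyl migration through the five-membered N4–C9a–C9–O–C12 orthoamide turns the δ-lactam into the spiro γ-lactone (ring D) and holds N4 as its ammonium salt, which in buffered acetic acid condenses with the pseudo-acid (γ-hydroxybutenolide) to the cyclic iminium ion 33, whose (Z)-carboxyl group adds to C5 and closes rings B and C as the N,O-acetal, with C5 set under thermodynamic control.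

## Compound list

1 | benzyl (2S)-1-(tert-butoxycarbonyl)-5-oxopyrrolidine-2-carboxylate | O=C(OCc1ccccc1)[C@@H]1CCC(=O)N1C(=O)OC(C)(C)C | starting material
2 | benzyl (2S)-1-(tert-butoxycarbonyl)-5-hydroxypyrrolidine-2-carboxylate (C5 epimers) | O=C(OCc1ccccc1)[C@@H]1CCC(O)N1C(=O)OC(C)(C)C | intermediate
3 | benzyl (2S)-1-(tert-butoxycarbonyl)-5-methoxypyrrolidine-2-carboxylate (C5 epimers) | O=C(OCc1ccccc1)[C@@H]1CCC(OC)N1C(=O)OC(C)(C)C | intermediate
4 | 3-methylfuran-2(5H)-one | CC1=CCOC1=O | starting material
5 | [(3-methylfuran-2-yl)oxy]tri(propan-2-yl)silane | Cc1ccoc1O[Si](C(C)C)(C(C)C)C(C)C | intermediate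
6 | benzyl (2S,5S)-1-(tert-butoxycarbonyl)-5-[(2S)-4-methyl-5-oxo-2,5-dihydrofuran-2-yl]pyrrolidine-2-carboxylate | O=C(OCc1ccccc1)[C@@H]1CC[C@@H]([C@@H]2C=C(C)C(=O)O2)N1C(=O)OC(C)(C)C | intermediate
7 | (2S,5S)-1-(tert-butoxycarbonyl)-5-[(2S,4S)-4-methyl-5-oxooxolan-2-yl]pyrrolidine-2-carboxylic acid | OC(=O)[C@@H]1CC[C@@H]([C@@H]2C[C@H](C)C(=O)O2)N1C(=O)OC(C)(C)C | intermediate
8 | S-ethyl (2S,5S)-1-(tert-butoxycarbonyl)-5-[(2S,4S)-4-methyl-5-oxooxolan-2-yl]pyrrolidine-2-carbothioate | CCSC(=O)[C@@H]1CC[C@@H]([C@@H]2C[C@H](C)C(=O)O2)N1C(=O)OC(C)(C)C | intermediate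
9 | (2S)-3-bromo-2-methylpropan-1-ol | BrC[C@@H](C)CO | starting material
10 | (2S)-3-bromo-2-methylpropanoic acid | BrC[C@@H](C)C(=O)O | intermediate
11 | (2S)-3-bromo-2-methylpropanoyl chloride | BrC[C@@H](C)C(=O)Cl | intermediate
12 | (2S,5S)-2-[(ethylsulfanyl)carbonyl]-5-[(2S,4S)-4-methyl-5-oxooxolan-2-yl]pyrrolidinium trifluoroacetate | CCSC(=O)[C@@H]1CC[C@@H]([C@@H]2C[C@H](C)C(=O)O2)[NH2+]1.[O-]C(=O)C(F)(F)F | intermediate
13 | S-ethyl (2S,5S)-1-[(2S)-3-bromo-2-methylpropanoyl]-5-[(2S,4S)-4-methyl-5-oxooxolan-2-yl]pyrrolidine-2-carbothioate | CCSC(=O)[C@@H]1CC[C@@H]([C@@H]2C[C@H](C)C(=O)O2)N1C(=O)[C@H](C)CBr | intermediate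
14 | (furan-3-yl)methanol | OCc1ccoc1 | starting material
15 | lithium (2-lithiofuran-3-yl)methanolate | [Li]OCc1ccoc1[Li] | intermediate
16 | trimethyl{3-[(trimethylsilyloxy)methyl]furan-2-yl}silane | C[Si](C)(C)OCc1ccoc1[Si](C)(C)C | intermediate
17 | [2-(trimethylsilyl)furan-3-yl]methanol | OCc1ccoc1[Si](C)(C)C | intermediate
18 | lithium [4-lithio-2-(trimethylsilyl)furan-3-yl]methanolate | [Li]OCc1c([Li])coc1[Si](C)(C)C | intermediate
19 | [4-iodo-2-(trimethylsilyl)furan-3-yl]methanol | OCc1c(I)coc1[Si](C)(C)C | intermediate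
20 | [4-iodo-2-(trimethylsilyl)furan-3-yl]methyl methanesulfonate | CS(=O)(=O)OCc1c(I)coc1[Si](C)(C)C | intermediate
21 | (4-iodo-3-methylfuran-2-yl)trimethylsilane | Cc1c(I)coc1[Si](C)(C)C | intermediate
22 | chloro[4-methyl-5-(trimethylsilyl)furan-3-yl]magnesium | Cc1c([Mg]Cl)coc1[Si](C)(C)C | intermediate
23 | 2-[4-methyl-5-(trimethylsilyl)furan-3-yl]ethan-1-ol | Cc1c(CCO)coc1[Si](C)(C)C | intermediate
24 | [4-(2-iodoethyl)-3-methylfuran-2-yl]trimethylsilane | Cc1c(CCI)coc1[Si](C)(C)C | intermediate
25 | iodo{2-[4-methyl-5-(trimethylsilyl)furan-3-yl]ethyl}zinc | Cc1c(CC[Zn]I)coc1[Si](C)(C)C | intermediate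
26 | (3S,5S)-5-[(2S,5S)-1-[(2S)-3-bromo-2-methylpropanoyl]-5-{3-[4-methyl-5-(trimethylsilyl)furan-3-yl]propanoyl}pyrrolidin-2-yl]-3-methyloxolan-2-one | Cc1c(CCC(=O)[C@@H]2CC[C@@H]([C@@H]3C[C@H](C)C(=O)O3)N2C(=O)[C@H](C)CBr)coc1[Si](C)(C)C | intermediate
27 | (3S,5S)-5-[(2S,5S)-1-[(2S)-3-iodo-2-methylpropanoyl]-5-{3-[4-methyl-5-(trimethylsilyl)furan-3-yl]propanoyl}pyrrolidin-2-yl]-3-methyloxolan-2-one | Cc1c(CCC(=O)[C@@H]2CC[C@@H]([C@@H]3C[C@H](C)C(=O)O3)N2C(=O)[C@H](C)CI)coc1[Si](C)(C)C | intermediate
28 | alkylsamarium diiodide from 27 (SmI2 group on C10 in place of iodine) | Cc1c(CCC(=O)[C@@H]2CC[C@@H]([C@@H]3C[C@H](C)C(=O)O3)N2C(=O)[C@H](C)C[Sm](I)I)coc1[Si](C)(C)C | intermediate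
29 | (3S,6R,8S,8aS)-8-hydroxy-6-methyl-3-[(2S,4S)-4-methyl-5-oxooxolan-2-yl]-8-{2-[4-methyl-5-(trimethylsilyl)furan-3-yl]ethyl}indolizidin-5-one | Cc1c(CC[C@](O)(C7)[C@@H]2CC[C@@H]([C@@H]3C[C@H](C)C(=O)O3)N2C(=O)[C@@H]7C)coc1[Si](C)(C)C | intermediate
30 | trimethylsilyl (Z)-2-methyl-4-oxobut-2-enoate carrying at C3 the 2-(indolizidinon-8-yl)ethyl chain of 29 | C[Si](C)(C)OC(=O)/C(C)=C(\C=O)CC[C@](O)(C7)[C@@H]2CC[C@@H]([C@@H]3C[C@H](C)C(=O)O3)N2C(=O)[C@@H]7C | intermediate
31 | 5-hydroxy-4-(2-{(3S,6R,8S,8aS)-8-hydroxy-6-methyl-3-[(2S,4S)-4-methyl-5-oxooxolan-2-yl]-5-oxoindolizidin-8-yl}ethyl)-3-methylfuran-2(5H)-one (hemiacetal epimers) | CC1=C(CC[C@](O)(C7)[C@@H]2CC[C@@H]([C@@H]3C[C@H](C)C(=O)O3)N2C(=O)[C@@H]7C)C(O)OC1=O | intermediate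
32 | (2S,5S)-2-[(2S,4R)-2-[2-(2-hydroxy-4-methyl-5-oxo-2,5-dihydrofuran-3-yl)ethyl]-4-methyl-5-oxooxolan-2-yl]-5-[(2S,4S)-4-methyl-5-oxooxolan-2-yl]pyrrolidinium chloride | CC1=C(CC[C@]3(C[C@@H](C)C(=O)O3)[C@@H]3CC[C@@H]([C@@H]4C[C@H](C)C(=O)O4)[NH2+]3)C(O)OC1=O.[Cl-] | intermediate
33 | pyrrolo[1,2-a]azepinium chloride with N4=C5 iminium, exocyclic (Z)-C(CH3)CO2H ylidene on C6, spiro ring D on C9 and ring E on C3 | OC(=O)/C(C)=C1/CC[C@]3(C[C@@H](C)C(=O)O3)[C@@H]3CC[C@@H]([C@@H]4C[C@H](C)C(=O)O4)[N+]3=C1.[Cl-] | intermediate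
34 | CNP0155196.1, pentacycle with rings A–E as in the overview, (3S,5S,9S,9aS,11R,18S,20S) | CC1=C2CC[C@]3(C[C@@H](C)C(=O)O3)[C@@H]3CC[C@@H]([C@@H]4C[C@H](C)C(=O)O4)N3[C@H]2OC1=O | target

## Step count and risks

Total steps: 18. Longest linear sequence: 10 steps (1, 3, 4, 5, 8, 14, 15, 16, 17, 18; the furan branch 9–13 followed by 14–18 is equally long).

Most likely to fail:

1. Step 18. The N→O acyl migration may stall at the strained bicyclic tetrahedral intermediate. Once nitrogen is no longer protonated, O→N back-migration to the lactam may outrun N,O-acetal formation, and C5 may not settle in the desired configuration. Fallback: starting from 31, the hemiacetal hydroxyl would be acetylated (Ac2O, pyridine, 0 °C; the tertiary C9–OH is not acylated) to the γ-acetoxybutenolide lactam F1. HCl in dioxane would then effect the acyl migration to the spirolactone ammonium chloride bearing the acetoxybutenolide F2. Addition of i-Pr2NEt in CH2Cl2 at −20 °C would release the amine next to a pseudo-ester that is far more electrophilic than the lactone, so that intramolecular displacement of acetate (N-alkylation by an activated γ-acyloxybutenolide) closes rings B and C and returns to the route at 34.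

2. Step 16. Electron transfer to the α-amido ketone may come first and lead to reductive loss of N4. The C10 radical or alkylsamarium may be quenched (1,5-hydrogen transfer, protonation) before it reaches C9, or the facial selectivity at C9 may be insufficient. Fallback with reversed roles (the ketyl is made on purpose and trapped by a tethered acceptor): starting from 8, Boc removal (TFA) and Schotten–Baumann acylation with methacryloyl chloride would give the N-methacryloyl thioester F3. Fukuyama coupling with 25 would give the N-methacryloyl ketone F4. SmI2, HMPA and t-BuOH in THF at −78 °C would bring about a ketyl–olefin radical cyclisation onto the methacrylamide terminus (6-endo), again forming C9–C10 in the same lactam ring. Protonation of the samarium enolate anti to the axial samarium alkoxide should set C11, and the sequence returns to the route at 29.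

3. Step 8. Acylation of the hindered 2,5-disubstituted pyrrolidine may be slower than hydrolysis of 11, and basic conditions may cause HBr elimination or epimerisation at C11 or at the thioester α-carbon. Fallback with the order of events changed: starting from 7, TFA would give the amino acid trifluoroacetate F5. Acylation with 11 in aqueous Na2CO3 at pH 8–9 and 0 °C (the conditions used for N-acylating proline with 3-halo-2-methylpropanoyl chlorides) would give the N-acyl acid F6. Thioesterification (EtSH, EDC·HCl, cat. DMAP) then returns to the route at 13.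

Further compounds
F1 | step 18 | 5-acetoxy-4-(2-{(3S,6R,8S,8aS)-8-hydroxy-6-methyl-3-[(2S,4S)-4-methyl-5-oxooxolan-2-yl]-5-oxoindolizidin-8-yl}ethyl)-3-methylfuran-2(5H)-one (C5 epimers) | CC1=C(CC[C@](O)(C7)[C@@H]2CC[C@@H]([C@@H]3C[C@H](C)C(=O)O3)N2C(=O)[C@@H]7C)C(OC(C)=O)OC1=O
F2 | step 18 | (2S,5S)-2-[(2S,4R)-2-[2-(2-acetoxy-4-methyl-5-oxo-2,5-dihydrofuran-3-yl)ethyl]-4-methyl-5-oxooxolan-2-yl]-5-[(2S,4S)-4-methyl-5-oxooxolan-2-yl]pyrrolidinium chloride | CC1=C(CC[C@]3(C[C@@H](C)C(=O)O3)[C@@H]3CC[C@@H]([C@@H]4C[C@H](C)C(=O)O4)[NH2+]3)C(OC(C)=O)OC1=O.[Cl-]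
F3 | step 16 | S-ethyl (2S,5S)-1-(2-methylprop-2-enoyl)-5-[(2S,4S)-4-methyl-5-oxooxolan-2-yl]pyrrolidine-2-carbothioate | CCSC(=O)[C@@H]1CC[C@@H]([C@@H]2C[C@H](C)C(=O)O2)N1C(=O)C(C)=C
F4 | step 16 | (3S,5S)-3-methyl-5-[(2S,5S)-1-(2-methylprop-2-enoyl)-5-{3-[4-methyl-5-(trimethylsilyl)furan-3-yl]propanoyl}pyrrolidin-2-yl]oxolan-2-one | Cc1c(CCC(=O)[C@@H]2CC[C@@H]([C@@H]3C[C@H](C)C(=O)O3)N2C(=O)C(C)=C)coc1[Si](C)(C)C
F5 | step 8 | (2S,5S)-2-carboxy-5-[(2S,4S)-4-methyl-5-oxooxolan-2-yl]pyrrolidinium trifluoroacetate | OC(=O)[C@@H]1CC[C@@H]([C@@H]2C[C@H](C)C(=O)O2)[NH2+]1.[O-]C(=O)C(F)(F)F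
F6 | step 8 | (2S,5S)-1-[(2S)-3-bromo-2-methylpropanoyl]-5-[(2S,4S)-4-methyl-5-oxooxolan-2-yl]pyrrolidine-2-carboxylic acid | OC(=O)[C@@H]1CC[C@@H]([C@@H]2C[C@H](C)C(=O)O2)N1C(=O)[C@H](C)CBr
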